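Beta and epsilon both held 0.20 M of starting material and differed in the other conformer charged, 6.5 × 10⁻⁴ M against 0.016 M.

common to all: starting material 0.20 M

| charge | other conformer | remark | time |
|---|---|---|---|
| beta | 6.5 × 10⁻⁴ M | run made earlier |  |
| epsilon | 0.016 M | run made earlier |  |
| cedar | 0.00120 M |  | 10 h |
| maple | 0.00250 M |  | 10 h |
| ash | 0.00500 M |  | 10 h |
| birch | 0.0100 M |  | 10 h |
| alder | 0.0200 M |  | 10 h |

| run | time / h | target / % | starting material / % |
|---|---|---|---|
| beta | 1.00 | 8.9 | 68.8 |
| beta | 2.00 | 14.8 | 51.8 |
| beta | 3.00 | 20.8 | 40.5 |
| beta | 4.00 | 24.9 | 32.2 |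
| beta | 5.00 | 26.8 | 26.2 |
| beta | 6.00 | 29.4 | 21.3 |
| beta | 8.00 | 33.9 | 15.5 |
| epsilon | 1.00 | 8.7 | 64.7 |
| epsilon | 2.00 | 14.7 | 47.6 |
| epsilon | 3.00 | 19.8 | 37.7 |
| epsilon | 4.00 | 22.9 | 29.9 |
| epsilon | 5.00 | 25.7 | 23.8 |
| epsilon | 6.00 | 28.0 | 19.9 |
| epsilon | 8.00 | 31.6 | 14.4 |

(scatter of a reading: 0.5 percentage points)

- the numbers in the tables scatter with a standard deviation of 0.5 percentage points
- "hardly changes" means that all values lie within two and a half points (for a concentration: within two and a half percent of the largest)

- amount of target at the end, in percent of the starting material and other conformer together charged for cedar, maple, ash, birch, alder, in this order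
- how the row runs (hardly changes / falls all the way / rises, then falls / falls, then rises / rises all the way)

The percentages have different denominators, so I turned them into concentrations. At 8.00 h the beta reading came to 0.06802 M of target and the epsilon reading to 0.06826 M. Epsilon carried 0.0154 M more other conformer, yet its target read higher by just 0.12 percentage points of the starting material, while a reading scatters by 0.5 points. So I counted target against starting material.

I took target as made at a rate k_P times the starting material present. Summing the beta curve by trapezoids gave an exposure S, the hours at full charge, of 3.17 h. Then k_P, the target reading over S, was 0.107 /h. The starting material readings went from 21.3 % to 15.5 % between 6.00 h and 8.00 h. Repeating that ratio gave 11.3 % at 10 h, and the last stretch added 2.9 points. That made the target stock T, the molar target of this charge of starting material at 10 h: 0.0738 M.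

The weak link was that this chain rested on the beta readings. I repeated the chain on epsilon: S was 2.94 h, k_P 0.107 /h, and T 0.0740 M.

Dividing T by the charge gave me 36.7 % for cedar and 33.5 % for alder, a lower figure.

The forecast, “The charged conformer seems to be a spectator”, gave 36.5 %, 36.3 %, 35.9 %, 35 % and 33.4 %, a row that falls all the way, its cedar lower than mine by 0.17 points.

The flasks gave 36.3 %, 36.1 %, 35.7 %, 34.9 % and 33.4 %, a row that falls all the way.

    starting material ⇌ other conformer (K = 0.170, k = 5.00 × 10⁻⁴ /min)
    2 starting material → homo dimer (k = 0.0110 /M/min)
    third conformer → third product (k = 0.00270 /min)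
    other conformer ⇌ third conformer (K = 11.0, k = 0.0430 /min)
    other conformer → isomer of the product (k = 0.0230 /min)
    starting material → target (k = 0.00180 /min)

The other conformer went on to the isomer of the product at 0.023 /min, 7.82 times faster than it returned to starting material at 0.00294 /min. Cedar's target came to 0.07304 M and alder's to 0.07348 M, though alder was charged with more other conformer. T over birch's charge of 0.210 M reads 35.1 %, and birch stood at 34.9 %.

(The runs were generated by integration for an exercise, noise included.)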